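**Strategy.** With atoms numbered in target-SMILES order, the oxepan-3-one ring (O28, C25, C23, C22, C21, C19, C29) is read as a 2,2-dimethylfuran-3(2H)-one (O28, C25, C23, C22, C29) whose C22–C29 bond has taken up C21 and C19. Irradiation of a 5-alkenyl furanone, whose tether carries C18 and C32 already set, makes C19–C29 and C21–C22 at once, closing the cyclohexane (C18, C19, C29–C32) and a cyclobutane. Strain-driven reductive opening of C22–C29 then gives the trans-fused oxepanone, and a Julia–Kocienski union with a separately built cis-hydroazulene sulfone followed by alkene saturation completes the skeleton.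

Key step: step 8

Remark: in step 12 the catalyst antipode is taken to be the one that delivers the (R)-adduct 20; the mirror-image catalyst would be used if the sense of induction is the opposite.

**Part 1 – oxepane half (C17–O34)**

Step 1
Reactants: 1 neryl acetate
Product: 2 (2Z)-3-methyl-6-oxohex-2-en-1-yl acetate
Conditions: O3, CH2Cl2, pyridine, −78 °C; Me2S
Reagents that add atoms: ozone, O=[O+][O-]
Why: Chemoselective ozonolysis should cleave only the remote trisubstituted alkene, because the 2,3-alkene is deactivated by the allylic acetate, and the Z geometry is untouched.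

Step 2
Reactants: 2 (2Z)-3-methyl-6-oxohex-2-en-1-yl acetate
Product: 4 (2Z)-3-methylhept-2-en-6-yn-1-ol, via enyne acetate 3 (not isolated)
Conditions: Ohira–Bestmann reagent, K2CO3, MeOH, 0 °C → rt
Reagents that add atoms: dimethyl (1-diazo-2-oxopropyl)phosphonate, CC(=O)C(=[N+]=[N-])P(=O)(OC)OC
Why: Seyferth–Gilbert homologation in its Ohira–Bestmann form turns the aldehyde into the terminal alkyne, and the same methanolic carbonate cleaves the allylic acetate.

Step 3
Reactants: 4 (2Z)-3-methylhept-2-en-6-yn-1-ol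
Product: 5 [(2R,3S)-3-(but-3-yn-1-yl)-3-methyloxiran-2-yl]methanol
Conditions: Ti(OiPr)4, D-(−)-diethyl tartrate, t-BuOOH, 4 Å MS, CH2Cl2, −20 °C
Reagents that add atoms: tert-butyl hydroperoxide, CC(C)(C)OO
Why: Sharpless asymmetric epoxidation with the D-tartrate should deliver oxygen to the face of the Z-allylic alcohol that gives the 2R,3S epoxide, which fixes the carbons that become C18 and C32.

Step 4
Reactants: 5 [(2R,3S)-3-(but-3-yn-1-yl)-3-methyloxiran-2-yl]methanol
Product: 6 (2S,3S)-3-methyl-2-(prop-1-en-2-yl)hept-6-yne-1,3-diol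
Conditions: isopropenylMgBr (excess), CuI (cat.), THF, −30 → 0 °C
Reagents that add atoms: isopropenylmagnesium bromide, CC(=C)[Mg]Br
Why: Copper-mediated SN2 opening of a 3,3-disubstituted 2,3-epoxy alcohol occurs at C2 because C3 is fully substituted, so C18 is set by inversion while the C32–O bond is retained; the hydroxyl and the alkyne C–H only consume Grignard reagent.

Step 5
Reactants: 6 (2S,3S)-3-methyl-2-(prop-1-en-2-yl)hept-6-yne-1,3-diol
Product: 7 (2S,3S)-1,3-bis(tert-butyldimethylsilyloxy)-3-methyl-2-(prop-1-en-2-yl)hept-6-yne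
Conditions: TBSOTf (2.5 equiv), 2,6-lutidine, CH2Cl2, −78 → 0 °C
Reagents that add atoms: tert-butyldimethylsilyl triflate, CC(C)(C)[Si](C)(C)OS(=O)(=O)C(F)(F)F
Why: Silyl triflate silylation caps both hydroxyls in one operation, and the bulky, robust TBS group on the tertiary oxygen keeps it from adding to the furanone or trapping the later C29 oxocarbenium, shields one ring face in step 8 and lasts to the final step.

Step 6
Reactants: 7 (2S,3S)-1,3-bis(tert-butyldimethylsilyloxy)-3-methyl-2-(prop-1-en-2-yl)hept-6-yne; 8 2-acetoxy-2-methylpropanoyl chloride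
Product: 9 (8S,9S)-8-(tert-butyldimethylsilyloxy)-9-[(tert-butyldimethylsilyloxy)methyl]-2,8,10-trimethyl-3-oxoundec-10-en-4-yn-2-yl acetate
Conditions: PdCl2(PPh3)2 (cat.), CuI (cat.), Et3N, THF, rt
Reagents that add atoms: none
Why: Acyl Sonogashira coupling of a terminal alkyne with a non-enolisable acid chloride gives the ynone (C22≡C29, C23=O) directly without strong base.

Step 7
Reactants: 9 the acetoxy ynone
Product: 11 5-[(3S,4S)-3-(tert-butyldimethylsilyloxy)-4-[(tert-butyldimethylsilyloxy)methyl]-3,5-dimethylhex-5-en-1-yl]-2,2-dimethylfuran-3(2H)-one, via hydroxy ynone 10 (not isolated)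
Conditions: K2CO3, MeOH, rt
Reagents that add atoms: none
Why: Methanolysis frees the tertiary alcohol, whose alkoxide closes onto the ynone by 5-endo-dig oxa-Michael addition, the standard base-mediated route from α′-hydroxy ynones to 3(2H)-furanones.

Step 8
Reactants: 11 the 5-alkenyl-2,2-dimethylfuran-3(2H)-one
Product: 12 tricyclic cyclobutane photoadduct (bis-TBS)
Conditions: hν (λ > 300 nm, Pyrex), degassed MeCN (high dilution), 0 °C
Reagents that add atoms: none
Why: Intramolecular enone–alkene [2+2] photocycloaddition, known for β-alkoxy enones such as 3(2H)-furanones: the triplet furanone bonds through its β-carbon C29 to the fully substituted alkene carbon C19, and the resulting 1,4-diradical (C22/C21) collapses to the cyclobutane. The cyclohexane is closed by 6-exo (1,6) attack at C19 and the cyclobutane by radical recombination C22–C21. C19 and C29 are controlled by C18 and C32 through a chair-like fold of the tether with the C17 arm and the C32 methyl equatorial and the C32 silyloxy group axial; that bulky axial group blocks its own face, so the four-membered ring forms on the opposite face with only the C19 methyl syn to it, and C22 follows from the enforced cis fusion of the cyclobutane to both neighbouring rings. The step needs straight (C29–C19, C22–C21) and not crossed closure, which the four-atom link between C29 and C19 secures because six-membered first closure outruns seven-membered closure, and it needs one π-face, which the equatorial C17 arm and the axial silyloxy group secure together.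

Step 9
Reactants: 12 tricyclic cyclobutane photoadduct
Product: 15 trans-fused bis-TBS oxepan-3-one, via oxepinium enol silane triflate 13 (not isolated), via enol silane 14 (not isolated)
Conditions: TMSOTf, 2,6-di-tert-butyl-4-methylpyridine, CH2Cl2, −78 °C; then Et3SiH, −78 → −30 °C; aq. NaHCO3
Reagents that add atoms: none
Why: Proposed new method: silylation of the C23 carbonyl should make the strained C22–C29 bond, which lies between the O28 lone pair (donor) and the activated carbonyl (acceptor), heterolyse to the seven-membered oxocarbenium ion and a C22=C23 silyl enol ether, after which Et3SiH delivers hydride axially to C29 on the face that C22 has left, anti to the axial C19 methyl and the axial C32 silyloxy group, to give the trans-fused ether, and the enol silane hydrolyses to the C23 ketone on work-up; the closest known reaction types are Lewis-acid ring opening of vicinal donor–acceptor cyclobutanes, de Mayo retro-aldol fragmentation of [2+2] adducts, and silane reduction of cyclic oxocarbenium ions in reductive etherification.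

Step 10
Reactants: 15 trans-fused bis-TBS oxepan-3-one
Product: 16 primary alcohol (C17–OH) with the C32 TBS ether retained
Conditions: HF·pyridine, excess pyridine, THF, 0 °C
Reagents that add atoms: none
Why: Buffered fluoride desilylation distinguishes the unhindered primary TBS ether from the hindered tertiary one.

Step 11
Reactants: 16 primary alcohol
Product: 17 C17 aldehyde
Conditions: Dess–Martin periodinane, NaHCO3, CH2Cl2, 0 °C → rt
Reagents that add atoms: none
Why: Dess–Martin oxidation under buffered, non-basic conditions gives the β-silyloxy aldehyde without retro-aldol loss and without epimerising C18, whose formyl group is in any case in the stable equatorial position.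

**Part 2 – hydroazulene sulfone (C1–C16)**

Step 12
Reactants: 18 cyclopent-2-en-1-one; 19 1-methoxy-2-methyl-1-(trimethylsilyloxy)prop-1-ene
Product: 20 methyl 2-methyl-2-[(1R)-3-(trimethylsilyloxy)cyclopent-2-en-1-yl]propanoate
Conditions: chiral o-tolyl oxazaborolidinium triflimide (10 mol %), toluene, −20 °C; non-aqueous work-up
Reagents that add atoms: none
Why: Enantioselective Mukaiyama–Michael addition, in which the chiral oxazaborolidinium Lewis acid shields one face of the bound enone so that the silyl ketene acetal sets C6 and creates the quaternary C12, and silyl transfer leaves the regiodefined enol silane.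

Step 13
Reactants: 20 the enol silane
Product: 23 methyl 2-methyl-2-[(1R)-2-methylidene-3-oxocyclopentyl]propanoate, via Mannich base 21 (not isolated), via ammonium iodide 22 (not isolated)
Conditions: Me2N=CH2 I (Eschenmoser's salt), CH2Cl2, rt; MeI, THF; DBU, 0 °C; used at once
Reagents that add atoms: N,N-dimethylmethyleneiminium iodide, C=[N+](C)C.[I-]
Why: Regiospecific Mannich reaction of the enol silane followed by quaternisation and E1cB elimination places the exocyclic methylene (C4) on C5 only.

Step 14
Reactants: 23 the α-methylene ketone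
Product: 25 methyl 2-methyl-2-[(1R,2R)-3-oxo-2-(prop-2-en-1-yl)cyclopentyl]propanoate, via magnesium enolate 24 (not isolated)
Conditions: vinylMgBr, CuBr·SMe2 (cat.), THF, −78 °C; AcOH, −78 °C; no chromatography
Reagents that add atoms: vinylmagnesium bromide, C=C[Mg]Br
Why: Copper-catalysed conjugate addition to the exocyclic enone builds the allyl arm, and kinetic protonation of the enolate anti to the bulky C6 substituent should give the cis-2,3-disubstituted ketone (C5).

Step 15
Reactants: 25 the cis ketone
Product: 26 methyl 2-methyl-2-[(1R,2R)-3-methylidene-2-(prop-2-en-1-yl)cyclopentyl]propanoate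
Conditions: Zn, CH2Br2, TiCl4, THF/CH2Cl2, 0 °C → rt
Reagents that add atoms: dibromomethane, BrCBr
Why: Lombardo methylenation is non-basic, so the epimerisable cis ketone is converted to the alkene without loss of C5 and without touching the ester.

Step 16
Reactants: 26 the exocyclic alkene
Product: 27 methyl 2-methyl-2-[(3R,4R,5R)-4-(prop-2-en-1-yl)-1-oxaspiro[2.4]heptan-5-yl]propanoate
Conditions: mCPBA (1 equiv), NaHCO3, CH2Cl2, 0 °C
Reagents that add atoms: 3-chloroperoxybenzoic acid, OOC(=O)c1cccc(Cl)c1
Why: Prilezhaev epoxidation picks the more nucleophilic 1,1-disubstituted alkene and attacks it from the face opposite the two cis carbon substituents, which sets the C9–O bond.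

Step 17
Reactants: 27 the spiro-epoxide
Product: 28 (1R,2R,3R)-3-(1-hydroxy-2-methylpropan-2-yl)-1-methyl-2-(prop-2-en-1-yl)cyclopentan-1-ol
Conditions: LiAlH4, THF, 0 °C → rt
Reagents that add atoms: none
Why: Hydride opens the epoxide at its CH2 terminus, leaving the tertiary alcohol with the C9 configuration of the epoxide (OH trans to the allyl group, methyl cis), and reduces the ester to the neopentyl alcohol.

Step 18
Reactants: 28 the diol
Product: 29 2-[(1R,2R,3R)-3-hydroxy-3-methyl-2-(prop-2-en-1-yl)cyclopentyl]-2-methylpropanal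
Conditions: TEMPO (cat.), PhI(OAc)2, CH2Cl2, rt
Reagents that add atoms: none
Why: Oxoammonium (TEMPO) oxidation is selective for the primary alcohol, and the aldehyde has no α-hydrogen.

Step 19
Reactants: 29 the aldehyde
Product: 30 4-[(1R,2R,3R)-3-hydroxy-3-methyl-2-(prop-2-en-1-yl)cyclopentyl]-2,4-dimethylpent-1-en-3-ol (both carbinol epimers)
Conditions: isopropenylMgBr (3 equiv), THF, −78 → 0 °C
Reagents that add atoms: isopropenylmagnesium bromide, CC(=C)[Mg]Br
Why: Grignard addition brings in C2 and C1, and the new carbinol centre is removed again in the next step.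

Step 20
Reactants: 30 the allylic alcohol
Product: 31 4-[(1R,2R,3R)-3-hydroxy-3-methyl-2-(prop-2-en-1-yl)cyclopentyl]-2,4-dimethylpent-1-en-3-one
Conditions: Dess–Martin periodinane, NaHCO3, CH2Cl2, rt
Reagents that add atoms: none
Why: Dess–Martin oxidation of the secondary allylic alcohol gives the isopropenyl ketone while the tertiary alcohol is inert.

Step 21
Reactants: 31 the dienone
Product: 32 (3R,3aR,8aR)-3-hydroxy-3,6,8,8-tetramethyl-2,3,3a,4,8,8a-hexahydroazulen-7(1H)-one
Conditions: Grubbs II catalyst (5 mol %), CH2Cl2, 40 °C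
Reagents that add atoms: none
Why: Ring-closing metathesis between the allyl group and the methacryloyl alkene closes the seven-membered ring as the 2-methyl enone (C2=C3), with the cis ring fusion already fixed by C5 and C6.

Step 22
Reactants: 32 the hydroxy enone
Product: 33 (3R,3aR,8aR)-3,6,8,8-tetramethyl-3-(triethylsilyloxy)-2,3,3a,4,8,8a-hexahydroazulen-7(1H)-one
Conditions: TESOTf, 2,6-lutidine, CH2Cl2, −78 → 0 °C
Reagents that add atoms: triethylsilyl triflate, CC[Si](CC)(CC)OS(=O)(=O)C(F)(F)F
Why: Silyl triflate protection of the tertiary alcohol keeps the later organometallic and carbanion steps clean.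

Step 23
Reactants: 33 the TES enone
Product: 34 7-methylidene diene (C15=C16H2)
Conditions: Cp2TiMe2, toluene, 70 °C
Reagents that add atoms: dimethyltitanocene, C[Ti](C)(C1C=CC=C1)C1C=CC=C1
Why: Petasis methylenation works on hindered, conjugated ketones where phosphorus ylides fail, and it is not basic.

Step 24
Reactants: 34 the diene
Product: 36 [(3R,3aR,7S,8aR)-3,6,8,8-tetramethyl-3-(triethylsilyloxy)-1,2,3,3a,4,7,8,8a-octahydroazulen-7-yl]methanol, via B-alkyl-9-BBN 35 (not isolated)
Conditions: 9-BBN, THF, rt → 50 °C; NaOH, H2O2, 0 °C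
Reagents that add atoms: hydrogen peroxide, OO
Why: Hydroboration–oxidation with 9-BBN attacks only the 1,1-disubstituted terminus of the diene, boron at C16, and delivers hydrogen to C15 from the convex face away from the cis-fused cyclopentane, which sets C15 with H15 cis to H6.

Step 25
Reactants: 36 the primary alcohol
Product: 37 1-phenyl-1H-tetrazol-5-yl sulfide of 36
Conditions: 1-phenyl-1H-tetrazole-5-thiol, PPh3, DIAD, THF, 0 °C → rt
Reagents that add atoms: 1-phenyl-1H-tetrazole-5-thiol, Sc1nnnn1-c1ccccc1
Why: Mitsunobu thioetherification of the primary alcohol proceeds at C16, which is not a stereocentre.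

Step 26
Reactants: 37 the sulfide
Product: 38 hydroazulene PT-sulfone
Conditions: (NH4)6Mo7O24·4H2O (cat.), 30 % H2O2, EtOH, 0 °C → rt
Reagents that add atoms: hydrogen peroxide, OO
Why: Molybdate-catalysed peroxide oxidation takes the sulfide to the sulfone much faster than it epoxidises the hindered trisubstituted alkene.

**Part 3 – union and completion**

Step 27
Reactants: 38 hydroazulene PT-sulfone; 17 C17 aldehyde
Product: 40 C16=C17 alkene (E/Z mixture), via potassium sulfonyl carbanion 39 (not isolated)
Conditions: KHMDS, THF, −78 °C; then 17, −78 °C → rt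
Reagents that add atoms: none
Why: Julia–Kocienski olefination, in which the premetalated PT-sulfone adds to the aldehyde in preference to the hindered ketone and Smiles rearrangement with loss of SO2 and the tetrazolone forms the C16=C17 bond, whose geometry does not matter.

Step 28
Reactants: 40 the C16=C17 alkene
Product: 41 bis-silyl ether of the target (32-O-TBS, 9-O-TES)
Conditions: KO2CN=NCO2K, AcOH, pyridine, MeOH, rt
Reagents that add atoms: none
Why: Diimide reduction saturates the 1,2-disubstituted alkene by concerted syn hydrogen transfer and leaves the trisubstituted ring alkene and the ketone alone.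

Step 29
Reactants: 41 the bis-silyl ether
Product: 42 the target
Conditions: HF·pyridine, THF, rt → 40 °C
Reagents that add atoms: none
Why: Fluoride-mediated desilylation removes both tertiary silyl ethers without touching the ketone, the alkene or any stereocentre.

**Compound list**

1 | neryl acetate, (2Z)-3,7-dimethylocta-2,6-dien-1-yl acetate | CC(=O)OC/C=C(C)\CCC=C(C)C | starting material
2 | (2Z)-3-methyl-6-oxohex-2-en-1-yl acetate | CC(=O)OC/C=C(C)\CCC=O | intermediate
3 | (2Z)-3-methylhept-2-en-6-yn-1-yl acetate | CC(=O)OC/C=C(C)\CCC#C | intermediate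
4 | (2Z)-3-methylhept-2-en-6-yn-1-ol | OC/C=C(C)\CCC#C | intermediate
5 | [(2R,3S)-3-(but-3-yn-1-yl)-3-methyloxiran-2-yl]methanol | OC[C@H]1O[C@@]1(C)CCC#C | intermediate
6 | (2S,3S)-3-methyl-2-(prop-1-en-2-yl)hept-6-yne-1,3-diol | OC[C@H](C(C)=C)[C@@](C)(O)CCC#C | intermediate
7 | (2S,3S)-1,3-bis(tert-butyldimethylsilyloxy)-3-methyl-2-(prop-1-en-2-yl)hept-6-yne | CC(C)(C)[Si](C)(C)OC[C@H](C(C)=C)[C@@](C)(O[Si](C)(C)C(C)(C)C)CCC#C | intermediate
8 | 2-acetoxy-2-methylpropanoyl chloride | CC(=O)OC(C)(C)C(Cl)=O | starting material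
9 | (8S,9S)-8-(tert-butyldimethylsilyloxy)-9-[(tert-butyldimethylsilyloxy)methyl]-2,8,10-trimethyl-3-oxoundec-10-en-4-yn-2-yl acetate | CC(C)(C)[Si](C)(C)OC[C@H](C(C)=C)[C@@](C)(O[Si](C)(C)C(C)(C)C)CCC#CC(=O)C(C)(C)OC(C)=O | intermediate
10 | 2-hydroxy ynone, the deacetylated form of 9 | CC(C)(C)[Si](C)(C)OC[C@H](C(C)=C)[C@@](C)(O[Si](C)(C)C(C)(C)C)CCC#CC(=O)C(C)(C)O | intermediate
11 | 5-[(3S,4S)-3-(tert-butyldimethylsilyloxy)-4-[(tert-butyldimethylsilyloxy)methyl]-3,5-dimethylhex-5-en-1-yl]-2,2-dimethylfuran-3(2H)-one | CC(C)(C)[Si](C)(C)OC[C@H](C(C)=C)[C@@](C)(O[Si](C)(C)C(C)(C)C)CCC1=CC(=O)C(C)(C)O1 | intermediate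
12 | photoadduct: cyclohexane (C18, C19, C29–C32) cis-fused to cyclobutane (C19, C21, C22, C29), itself cis-fused to the 2,2-dimethyloxolan-3-one; C19-methyl, O28, C32-OTBS and the C17 CH2OTBS arm on one face, C21, C22 and the C32-methyl on the other | CC(C)(C)[Si](C)(C)OC[C@@H]1[C@@]2(C)C[C@@H]3C(=O)C(C)(C)O[C@]23CC[C@]1(C)O[Si](C)(C)C(C)(C)C | intermediate
13 | ring-opened oxepinium ion (O28=C29) carrying the C22=C23 trimethylsilyl enol ether, triflate salt | CC(C)(C)[Si](C)(C)OC[C@@H]1[C@@]2(C)CC=C(O[Si](C)(C)C)C(C)(C)[O+]=C2CC[C@]1(C)O[Si](C)(C)C(C)(C)C.[O-]S(=O)(=O)C(F)(F)F | intermediate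
14 | trimethylsilyl enol ether of 15 (C22=C23), C29–H in place | CC(C)(C)[Si](C)(C)OC[C@@H]1[C@@]2(C)CC=C(O[Si](C)(C)C)C(C)(C)O[C@@H]2CC[C@]1(C)O[Si](C)(C)C(C)(C)C | intermediate
15 | trans-fused oxepan-3-one on cyclohexane, 17-O-TBS and 32-O-TBS; C29–H anti to the C19-methyl, C18, C19 and C32 arranged as in the target | CC(C)(C)[Si](C)(C)OC[C@@H]1[C@@]2(C)CCC(=O)C(C)(C)O[C@@H]2CC[C@]1(C)O[Si](C)(C)C(C)(C)C | intermediate
16 | C17 primary alcohol of 15, 32-O-TBS retained | OC[C@@H]1[C@@]2(C)CCC(=O)C(C)(C)O[C@@H]2CC[C@]1(C)O[Si](C)(C)C(C)(C)C | intermediate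
17 | C17 aldehyde, 32-O-TBS retained, stereocentres as in 15 | O=C[C@@H]1[C@@]2(C)CCC(=O)C(C)(C)O[C@@H]2CC[C@]1(C)O[Si](C)(C)C(C)(C)C | intermediate
18 | cyclopent-2-en-1-one | O=C1C=CCC1 | starting material
19 | 1-methoxy-2-methyl-1-(trimethylsilyloxy)prop-1-ene | COC(O[Si](C)(C)C)=C(C)C | starting material
20 | methyl 2-methyl-2-[(1R)-3-(trimethylsilyloxy)cyclopent-2-en-1-yl]propanoate | C[Si](C)(C)OC1=C[C@@H](CC1)C(C)(C)C(=O)OC | intermediate
21 | trans Mannich base, methyl 2-[(1R,2R)-2-[(dimethylamino)methyl]-3-oxocyclopentyl]-2-methylpropanoate | CN(C)C[C@H]1[C@@H](CCC1=O)C(C)(C)C(=O)OC | intermediate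
22 | trimethylammonium iodide of 21 | C[N+](C)(C)C[C@H]1[C@@H](CCC1=O)C(C)(C)C(=O)OC.[I-] | intermediate
23 | methyl 2-methyl-2-[(1R)-2-methylidene-3-oxocyclopentyl]propanoate | C=C1[C@@H](CCC1=O)C(C)(C)C(=O)OC | intermediate
24 | bromomagnesium enolate of 25 | Br[Mg]OC1=C(CC=C)[C@@H](CC1)C(C)(C)C(=O)OC | intermediate
25 | methyl 2-methyl-2-[(1R,2R)-3-oxo-2-(prop-2-en-1-yl)cyclopentyl]propanoate (2,3-cis) | C=CC[C@@H]1[C@@H](CCC1=O)C(C)(C)C(=O)OC | intermediate
26 | methyl 2-methyl-2-[(1R,2R)-3-methylidene-2-(prop-2-en-1-yl)cyclopentyl]propanoate | C=CC[C@@H]1[C@@H](CCC1=C)C(C)(C)C(=O)OC | intermediate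
27 | methyl 2-methyl-2-[(3R,4R,5R)-4-(prop-2-en-1-yl)-1-oxaspiro[2.4]heptan-5-yl]propanoate | C=CC[C@@H]1[C@@H](CC[C@]12CO2)C(C)(C)C(=O)OC | intermediate
28 | (1R,2R,3R)-3-(1-hydroxy-2-methylpropan-2-yl)-1-methyl-2-(prop-2-en-1-yl)cyclopentan-1-ol | C=CC[C@@H]1[C@@H](CC[C@@]1(C)O)C(C)(C)CO | intermediate
29 | 2-[(1R,2R,3R)-3-hydroxy-3-methyl-2-(prop-2-en-1-yl)cyclopentyl]-2-methylpropanal | C=CC[C@@H]1[C@@H](CC[C@@]1(C)O)C(C)(C)C=O | intermediate
30 | 4-[(1R,2R,3R)-3-hydroxy-3-methyl-2-(prop-2-en-1-yl)cyclopentyl]-2,4-dimethylpent-1-en-3-ol, both carbinol epimers | C=CC[C@@H]1[C@@H](CC[C@@]1(C)O)C(C)(C)C(O)C(C)=C | intermediate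
31 | 4-[(1R,2R,3R)-3-hydroxy-3-methyl-2-(prop-2-en-1-yl)cyclopentyl]-2,4-dimethylpent-1-en-3-one | C=CC[C@@H]1[C@@H](CC[C@@]1(C)O)C(C)(C)C(=O)C(C)=C | intermediate
32 | (3R,3aR,8aR)-3-hydroxy-3,6,8,8-tetramethyl-2,3,3a,4,8,8a-hexahydroazulen-7(1H)-one (cis-fused) | CC1=CC[C@@H]2[C@@H](CC[C@@]2(C)O)C(C)(C)C1=O | intermediate
33 | (3R,3aR,8aR)-3,6,8,8-tetramethyl-3-(triethylsilyloxy)-2,3,3a,4,8,8a-hexahydroazulen-7(1H)-one | CC1=CC[C@@H]2[C@@H](CC[C@@]2(C)O[Si](CC)(CC)CC)C(C)(C)C1=O | intermediate
34 | diene: 33 with C7=O replaced by C7=CH2, stereocentres as in 33 | CC1=CC[C@@H]2[C@@H](CC[C@@]2(C)O[Si](CC)(CC)CC)C(C)(C)C1=C | intermediate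
35 | B-alkyl-9-borabicyclo[3.3.1]nonane adduct of 34, boron on C16 | CC1=CC[C@@H]2[C@@H](CC[C@@]2(C)O[Si](CC)(CC)CC)C(C)(C)[C@H]1CB1C2CCCC1CCC2 | intermediate
36 | [(3R,3aR,7S,8aR)-3,6,8,8-tetramethyl-3-(triethylsilyloxy)-1,2,3,3a,4,7,8,8a-octahydroazulen-7-yl]methanol | CC1=CC[C@@H]2[C@@H](CC[C@@]2(C)O[Si](CC)(CC)CC)C(C)(C)[C@H]1CO | intermediate
37 | 1-phenyl-1H-tetrazol-5-yl sulfide of 36, stereocentres unchanged | CC1=CC[C@@H]2[C@@H](CC[C@@]2(C)O[Si](CC)(CC)CC)C(C)(C)[C@H]1CSc1nnnn1-c1ccccc1 | intermediate
38 | 1-phenyl-1H-tetrazol-5-yl sulfone of 36, stereocentres unchanged | CC1=CC[C@@H]2[C@@H](CC[C@@]2(C)O[Si](CC)(CC)CC)C(C)(C)[C@H]1CS(=O)(=O)c1nnnn1-c1ccccc1 | intermediate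
39 | potassium α-sulfonyl carbanion of 38 (C16) | CC1=CC[C@@H]2[C@@H](CC[C@@]2(C)O[Si](CC)(CC)CC)C(C)(C)[C@H]1[CH-]S(=O)(=O)c1nnnn1-c1ccccc1.[K+] | intermediate
40 | 16,17-didehydro bis-silyl ether of the target (E/Z), all stereocentres as in the target | CC1=CC[C@@H]2[C@@H](CC[C@@]2(C)O[Si](CC)(CC)CC)C(C)(C)[C@H]1C=C[C@@H]1[C@@]2(C)CCC(=O)C(C)(C)O[C@@H]2CC[C@]1(C)O[Si](C)(C)C(C)(C)C | intermediate
41 | 9-O-TES 32-O-TBS ether of the target | CC1=CC[C@@H]2[C@@H](CC[C@@]2(C)O[Si](CC)(CC)CC)C(C)(C)[C@H]1CC[C@@H]1[C@@]2(C)CCC(=O)C(C)(C)O[C@@H]2CC[C@]1(C)O[Si](C)(C)C(C)(C)C | intermediate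
42 | target | CC1=CC[C@@H]2[C@@H](CC[C@@]2(C)O)C(C)(C)[C@H]1CC[C@@H]1[C@@]2(C)CCC(=O)C(C)(C)O[C@@H]2CC[C@]1(C)O | target

**Step count and risk**

Total: 29 steps. Longest linear sequence: 18 steps (steps 12–29, from cyclopent-2-en-1-one); the oxepane half needs 11 steps to aldehyde 17.

1. Step 9 (proposed new method). The silyl triflate may activate the C23 carbonyl for direct hydride reduction before the C22–C29 bond breaks, the oxocarbenium may be reduced from the wrong face, or silyl groups may be lost. The fallback separates bond cleavage from reduction with known chemistry and sets out from 12. Aqueous acid (TsOH, wet acetone) would effect the de Mayo-type hydrolytic retro-aldol opening of the 2-alkoxycyclobutyl ketone to the ring-opened hydroxy diketone F1, in which C29 is a cyclohexanone carbonyl and C25 carries a free tertiary hydroxyl. Established reductive etherification of this hydroxy ketone (Et3SiH with BiBr3 or TMSOTf, through the seven-membered hemiketal) would then close the oxepane with axial hydride delivery and come back to the route at 15.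

2. Step 8. The tether may fold without enough facial bias, so that the enone adds to both faces of the isopropenyl group. The fallback ties O17 and O34 into a ring and sets out from diol 6. tBu2Si(OTf)2 and 2,6-lutidine would give the cyclic di-tert-butylsilylene alkyne F2; acyl Sonogashira coupling with 8 would give the silylene ynone acetate F3; K2CO3 in methanol would give the silylene furanone F4. Irradiation of F4, in which the C18–C32 rotamer is frozen and a tert-butyl group covers the face to be blocked, should give the silylene photoadduct F5. HF·pyridine would release the diol photoadduct F6, and TBSOTf with 2,6-lutidine would return it to the route at 12.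

3. Step 27. Addition of the branched sulfonyl carbanion to the hindered, enolisable β-silyloxy aldehyde may be slower than proton transfer, which would return both partners or epimerise C18. The fallback replaces sulfur by phosphorus and sets out from alcohol 36. I2, PPh3 and imidazole would give the primary iodide F7; heating with PPh3 in acetonitrile would give the phosphonium iodide F8; its ylide (NaHMDS, THF, −78 °C), which is more nucleophilic and less basic towards the aldehyde, would undergo Wittig olefination with 17 and come back to the route at 40.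

**Further compounds**

F1 | step 9 | hydroxy diketone: 2-oxocyclohexane bearing at C19 the methyl group and the 5-hydroxy-5-methyl-4-oxohexyl-type chain CH2CH2C(=O)C(CH3)2OH, with 17-O-TBS and 32-O-TBS | CC(C)(C)[Si](C)(C)OC[C@@H]1[C@@](C)(CCC(=O)C(C)(C)O)C(=O)CC[C@]1(C)O[Si](C)(C)C(C)(C)C
F2 | step 8 | cyclic di-tert-butylsilylene of diol 6 | CC(C)(C)[Si]1(C(C)(C)C)OC[C@H](C(C)=C)[C@](C)(CCC#C)O1
F3 | step 8 | silylene ynone acetate | CC(C)(C)[Si]1(C(C)(C)C)OC[C@H](C(C)=C)[C@](C)(CCC#CC(=O)C(C)(C)OC(C)=O)O1
F4 | step 8 | silylene 5-alkenyl-2,2-dimethylfuran-3(2H)-one | CC(C)(C)[Si]1(C(C)(C)C)OC[C@H](C(C)=C)[C@](C)(CCC2=CC(=O)C(C)(C)O2)O1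
F5 | step 8 | silylene-bridged cyclobutane photoadduct | CC(C)(C)[Si]4(C(C)(C)C)OC[C@@H]1[C@@]2(C)C[C@@H]3C(=O)C(C)(C)O[C@]23CC[C@]1(C)O4
F6 | step 8 | diol photoadduct (C17–OH and C32–OH free) | OC[C@@H]1[C@@]2(C)C[C@@H]3C(=O)C(C)(C)O[C@]23CC[C@]1(C)O
F7 | step 27 | C16 iodide of the hydroazulene, 9-O-TES | CC1=CC[C@@H]2[C@@H](CC[C@@]2(C)O[Si](CC)(CC)CC)C(C)(C)[C@H]1CI
F8 | step 27 | C16 triphenylphosphonium iodide of the hydroazulene, 9-O-TES | CC1=CC[C@@H]2[C@@H](CC[C@@]2(C)O[Si](CC)(CC)CC)C(C)(C)[C@H]1C[P+](c1ccccc1)(c1ccccc1)c1ccccc1.[I-]
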